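**Strategy**

The benzo ring of the dihydrobenzofuran (ring A: C3a, C4, C5, C6, C7, C7a) is introduced as a quinone monoketal, 3,4,4-trimethoxycyclohexa-2,5-dienone: its ketal carbon becomes C7a, the β-carbon of its methoxy-free enone becomes C3a, its enol-ether carbon is C7 and its carbonyl is C5. In one telescoped operation an enantiopure β-silyloxy silyl ketene acetal (C2, C3, guaiacyl ring) adds at C3a, and the C2 oxygen then replaces a ketal methoxy group at C7a while ring A aromatises. The step exploits the para relation of O1 and C5 and the C7 methoxy group in ring A; the C5 phenol so formed carries the stilbene through triflate and Heck coupling.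

Key step: step 6

Remark: benzofuran numbering (O1, C2, C3, C3a, C4 to C7, C7a) is used for the target and its precursors. Step 6 is run in one flask without isolation, and its two changes of medium are counted as part of one operation. Ketene acetal 5 is used as its mixture of double-bond isomers, which has no consequence because C3 is equilibrated in step 7.

**Route**

Step 1
Reactants: 1 acetovanillone, 1-(4-hydroxy-3-methoxyphenyl)ethan-1-one
Product: 2 1-[3-methoxy-4-(methoxymethoxy)phenyl]ethan-1-one
Conditions: MOMCl (1.3 equiv), iPr2NEt (1.5 equiv), CH2Cl2, 0 °C to rt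
Reagents that add atoms: chloromethyl methyl ether, COCCl
Why: O-alkylation of the acidic para-acyl phenol (Williamson-type) should give a MOM ether that survives the basic and mildly acidic steps and is removed only at the end.

Step 2
Reactants: 2 1-[3-methoxy-4-(methoxymethoxy)phenyl]ethan-1-one
Product: 3 methyl 3-[3-methoxy-4-(methoxymethoxy)phenyl]-3-oxopropanoate
Conditions: NaH (2.5 equiv), dimethyl carbonate (4 equiv), THF, reflux; AcOH quench
Reagents that add atoms: dimethyl carbonate, COC(=O)OC
Why: crossed Claisen condensation of the methyl ketone enolate with the non-enolisable carbonate should be driven by formation of the β-keto ester enolate.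

Step 3
Reactants: 3 methyl 3-[3-methoxy-4-(methoxymethoxy)phenyl]-3-oxopropanoate
Product: 4 methyl (3R)-3-hydroxy-3-[3-methoxy-4-(methoxymethoxy)phenyl]propanoate
Conditions: RuCl[(R,R)-TsDPEN](p-cymene) (1 mol%), HCO2H/Et3N (5:2), 35 °C
Reagents that add atoms: none
Why: Noyori–Ikariya asymmetric transfer hydrogenation of an aryl β-keto ester, in which the (R,R)-ligand should deliver hydride to the ketone face that gives the (R)-carbinol, the future C2.

Step 4
Reactants: 4 methyl (3R)-3-hydroxy-3-[3-methoxy-4-(methoxymethoxy)phenyl]propanoate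
Product: 5 (3R)-1-methoxy-3-[3-methoxy-4-(methoxymethoxy)phenyl]-1,3-bis(trimethylsilyloxy)prop-1-ene (mixture of double-bond isomers)
Conditions: LDA (2.3 equiv), THF, −78 °C; TMSCl (2.6 equiv), −78 °C to rt; pentane, filtration, used crude
Reagents that add atoms: chlorotrimethylsilane, C[Si](C)(C)Cl
Why: double deprotonation should give the alkoxide–enolate dianion (Fráter–Seebach type), whose alkoxide cannot leave, and O-silylation of both oxygens gives the silyl ketene acetal with C2 untouched.

Step 5
Reactants: 6 3,4-dimethoxyphenol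
Product: 7 3,4,4-trimethoxycyclohexa-2,5-dien-1-one
Conditions: PhI(OAc)2 (1.1 equiv), MeOH, 0 °C
Reagents that add atoms: methanol, CO
Why: oxidative dearomatisation of a para-methoxyphenol, in which methanol should trap the phenoxenium ion para to the hydroxyl to give the quinone monoketal.

Step 6
Reactants: 5 (3R)-1-methoxy-3-[3-methoxy-4-(methoxymethoxy)phenyl]-1,3-bis(trimethylsilyloxy)prop-1-ene; 7 3,4,4-trimethoxycyclohexa-2,5-dien-1-one
Product: 11 methyl (2R)-5-hydroxy-7-methoxy-2-[3-methoxy-4-(methoxymethoxy)phenyl]-2,3-dihydro-1-benzofuran-3-carboxylate as a mixture of C3 epimers, via silyl enol ether Michael adduct 8 (not isolated), via hydroxy keto ketal 9 (not isolated), via bicyclic mixed ketal 10 (not isolated)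
Conditions: (a) 7 (1.3 equiv), LiClO4 (10 mol%), MeCN, 0 to 40 °C; (b) K2CO3 (0.1 equiv), MeOH, 0 °C, then evaporation; (c) PPTS (0.5 equiv), 5 Å molecular sieves, toluene, 60 °C
Reagents that add atoms: none
Why: Proposed new method: the silyl ketene acetal should add in Mukaiyama–Michael fashion to the β-carbon of the methoxy-free enone of 7, next to the ketal carbon, which makes the C3–C3a bond; after methanolysis of both silyl groups, the pyridinium acid ionises the dimethyl ketal, the C2 hydroxyl traps the oxocarbenium ion (O1–C7a bond), and loss of the second methanol with enolisation aromatises ring A to the C5 phenol. The closest known reaction type is the Michael addition of 1,3-dicarbonyl compounds to quinone monoketals followed by acid-induced cyclisation with loss of two methanol to 5-hydroxybenzofurans; new here are a mono-ester silyl ketene acetal as donor and an sp3 carbinol oxygen as the nucleophile in the ketal exchange. The dihydrofuran ring closes 5-exo-trig on the oxocarbenium carbon. C2 is carried over unchanged from 4 because its C–O bond is never broken, C3 is formed without reliable control and is corrected in step 7, and the transient ring stereocentre at C3a vanishes on aromatisation. The step needs site selectivity for the enone without methoxy, which the vinylogous-ester deactivation of the other enone and the soft donor should secure, and it needs ketal exchange to outrun simple loss of methanol to an uncyclised dimethoxyphenol, which desilylation to ketone 9 before any acid and the five-membered intramolecular trapping are meant to secure.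

Step 7
Reactants: 11 methyl (2R)-5-hydroxy-7-methoxy-2-[3-methoxy-4-(methoxymethoxy)phenyl]-2,3-dihydro-1-benzofuran-3-carboxylate (C3 epimers)
Product: 12 methyl (2R,3R)-5-hydroxy-7-methoxy-2-[3-methoxy-4-(methoxymethoxy)phenyl]-2,3-dihydro-1-benzofuran-3-carboxylate (2,3-trans)
Conditions: NaOMe (2.5 equiv), MeOH, argon, 0 °C to rt; AcOH quench
Reagents that add atoms: none
Why: base-mediated epimerisation at the benzylic ester α-carbon should converge on the thermodynamically favoured 2,3-trans isomer without touching C2; the C5 phenoxide present under these conditions makes O1 a poor leaving group and so disfavours ring opening by β-elimination, and methoxide cannot transesterify a methyl ester.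

Step 8
Reactants: 12 methyl (2R,3R)-5-hydroxy-7-methoxy-2-[3-methoxy-4-(methoxymethoxy)phenyl]-2,3-dihydro-1-benzofuran-3-carboxylate
Product: 13 methyl (2R,3R)-7-methoxy-2-[3-methoxy-4-(methoxymethoxy)phenyl]-5-(trifluoromethanesulfonyloxy)-2,3-dihydro-1-benzofuran-3-carboxylate
Conditions: Tf2O (1.2 equiv), pyridine (3 equiv), CH2Cl2, −20 to 0 °C
Reagents that add atoms: trifluoromethanesulfonic anhydride, O=S(=O)(OS(=O)(=O)C(F)(F)F)C(F)(F)F
Why: O-sulfonylation of the only free hydroxyl should turn the former quinone carbonyl position C5 into a cross-coupling handle.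

Step 9
Reactants: 13 methyl (2R,3R)-7-methoxy-2-[3-methoxy-4-(methoxymethoxy)phenyl]-5-(trifluoromethanesulfonyloxy)-2,3-dihydro-1-benzofuran-3-carboxylate
Product: 14 (2R,3S)-3-(hydroxymethyl)-7-methoxy-2-[3-methoxy-4-(methoxymethoxy)phenyl]-2,3-dihydro-1-benzofuran-5-yl trifluoromethanesulfonate
Conditions: DIBAL-H (3 equiv), CH2Cl2, −78 to 0 °C; Rochelle salt work-up
Reagents that add atoms: none
Why: hydride reduction of the methyl ester to the primary alcohol, which the aryl triflate and MOM ether should tolerate at low temperature; C3 is no longer epimerisable afterwards (the descriptor changes from 3R to 3S only through the priority change).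

Step 10
Reactants: 15 3,5-dihydroxybenzaldehyde
Product: 16 3,5-bis(methoxymethoxy)benzaldehyde
Conditions: MOMCl (2.6 equiv), iPr2NEt (3 equiv), CH2Cl2, 0 °C to rt
Reagents that add atoms: chloromethyl methyl ether, COCCl
Why: double O-alkylation of the resorcinol hydroxyls (Williamson-type) puts the same acid-labile group on all three phenols of the target.

Step 11
Reactants: 16 3,5-bis(methoxymethoxy)benzaldehyde
Product: 17 1-ethenyl-3,5-bis(methoxymethoxy)benzene
Conditions: Ph3PCH3Br (1.3 equiv), KOtBu (1.25 equiv), THF, 0 °C to rt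
Reagents that add atoms: methyltriphenylphosphonium bromide, C[P+](c1ccccc1)(c1ccccc1)c1ccccc1.[Br-]
Why: Wittig methylenation of an aromatic aldehyde with the non-stabilised ylide should give the styrene.

Step 12
Reactants: 14 (2R,3S)-3-(hydroxymethyl)-7-methoxy-2-[3-methoxy-4-(methoxymethoxy)phenyl]-2,3-dihydro-1-benzofuran-5-yl trifluoromethanesulfonate; 17 1-ethenyl-3,5-bis(methoxymethoxy)benzene
Product: 18 [(2R,3S)-5-[(E)-2-[3,5-bis(methoxymethoxy)phenyl]ethenyl]-7-methoxy-2-[3-methoxy-4-(methoxymethoxy)phenyl]-2,3-dihydro-1-benzofuran-3-yl]methanol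
Conditions: PdCl2(PPh3)2 (5 mol%), LiCl (3 equiv), Et3N (3 equiv), DMF, 100 °C
Reagents that add atoms: none
Why: Mizoroki–Heck reaction of the unhindered aryl triflate with the styrene, in which chloride should hold the neutral pathway so that the aryl group adds to the terminal carbon and syn β-hydride elimination gives the (E)-stilbene.

Step 13
Reactants: 18 [(2R,3S)-5-[(E)-2-[3,5-bis(methoxymethoxy)phenyl]ethenyl]-7-methoxy-2-[3-methoxy-4-(methoxymethoxy)phenyl]-2,3-dihydro-1-benzofuran-3-yl]methanol
Product: 19 Gnetofuran A, 5-[(E)-2-[(2R,3S)-2-(4-hydroxy-3-methoxyphenyl)-3-(hydroxymethyl)-7-methoxy-2,3-dihydro-1-benzofuran-5-yl]ethenyl]benzene-1,3-diol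
Conditions: HCl (3 M aq.), MeOH/THF, rt to 40 °C
Reagents that add atoms: none
Why: acid-catalysed acetal cleavage should remove the three MOM ethers in one step under conditions mild enough to leave the benzylic C2–O1 bond, both stereocentres and the stilbene intact.

**Compound list**

1 | acetovanillone, 1-(4-hydroxy-3-methoxyphenyl)ethan-1-one | CC(=O)c1ccc(O)c(OC)c1 | starting material
2 | 1-[3-methoxy-4-(methoxymethoxy)phenyl]ethan-1-one | CC(=O)c1ccc(OCOC)c(OC)c1 | intermediate
3 | methyl 3-[3-methoxy-4-(methoxymethoxy)phenyl]-3-oxopropanoate | COC(=O)CC(=O)c1ccc(OCOC)c(OC)c1 | intermediate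
4 | methyl (3R)-3-hydroxy-3-[3-methoxy-4-(methoxymethoxy)phenyl]propanoate | COC(=O)C[C@@H](O)c1ccc(OCOC)c(OC)c1 | intermediate
5 | (3R)-1-methoxy-3-[3-methoxy-4-(methoxymethoxy)phenyl]-1,3-bis(trimethylsilyloxy)prop-1-ene, double-bond isomers | COC(O[Si](C)(C)C)=C[C@@H](O[Si](C)(C)C)c1ccc(OCOC)c(OC)c1 | intermediate
6 | 3,4-dimethoxyphenol | COc1ccc(O)cc1OC | starting material
7 | 3,4,4-trimethoxycyclohexa-2,5-dien-1-one | COC1=CC(=O)C=CC1(OC)OC | intermediate
8 | methyl (3R)-3-[3-methoxy-4-(methoxymethoxy)phenyl]-2-[5,6,6-trimethoxy-3-(trimethylsilyloxy)cyclohexa-2,4-dien-1-yl]-3-(trimethylsilyloxy)propanoate, new centres unassigned | COC(=O)C(C1C=C(O[Si](C)(C)C)C=C(OC)C1(OC)OC)[C@@H](O[Si](C)(C)C)c1ccc(OCOC)c(OC)c1 | intermediate (not isolated)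
9 | methyl (3R)-3-hydroxy-3-[3-methoxy-4-(methoxymethoxy)phenyl]-2-(2,2,3-trimethoxy-5-oxocyclohex-3-en-1-yl)propanoate, new centres unassigned | COC(=O)C(C1CC(=O)C=C(OC)C1(OC)OC)[C@@H](O)c1ccc(OCOC)c(OC)c1 | intermediate (not isolated)
10 | methyl (2R)-7,7a-dimethoxy-2-[3-methoxy-4-(methoxymethoxy)phenyl]-5-oxo-2,3,3a,4,5,7a-hexahydro-1-benzofuran-3-carboxylate, other centres unassigned | COC(=O)C1C2CC(=O)C=C(OC)C2(OC)O[C@H]1c1ccc(OCOC)c(OC)c1 | intermediate (not isolated)
11 | methyl (2R)-5-hydroxy-7-methoxy-2-[3-methoxy-4-(methoxymethoxy)phenyl]-2,3-dihydro-1-benzofuran-3-carboxylate, C3 epimers | COc1cc([C@@H]2Oc3c(OC)cc(O)cc3C2C(=O)OC)ccc1OCOC | intermediate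
12 | methyl (2R,3R)-5-hydroxy-7-methoxy-2-[3-methoxy-4-(methoxymethoxy)phenyl]-2,3-dihydro-1-benzofuran-3-carboxylate | COc1cc([C@@H]2Oc3c(OC)cc(O)cc3[C@H]2C(=O)OC)ccc1OCOC | intermediate
13 | methyl (2R,3R)-7-methoxy-2-[3-methoxy-4-(methoxymethoxy)phenyl]-5-(trifluoromethanesulfonyloxy)-2,3-dihydro-1-benzofuran-3-carboxylate | COc1cc([C@@H]2Oc3c(OC)cc(OS(=O)(=O)C(F)(F)F)cc3[C@H]2C(=O)OC)ccc1OCOC | intermediate
14 | (2R,3S)-3-(hydroxymethyl)-7-methoxy-2-[3-methoxy-4-(methoxymethoxy)phenyl]-2,3-dihydro-1-benzofuran-5-yl trifluoromethanesulfonate | COc1cc([C@@H]2Oc3c(OC)cc(OS(=O)(=O)C(F)(F)F)cc3[C@H]2CO)ccc1OCOC | intermediate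
15 | 3,5-dihydroxybenzaldehyde | O=Cc1cc(O)cc(O)c1 | starting material
16 | 3,5-bis(methoxymethoxy)benzaldehyde | COCOc1cc(C=O)cc(OCOC)c1 | intermediate
17 | 1-ethenyl-3,5-bis(methoxymethoxy)benzene | C=Cc1cc(OCOC)cc(OCOC)c1 | intermediate
18 | [(2R,3S)-5-[(E)-2-[3,5-bis(methoxymethoxy)phenyl]ethenyl]-7-methoxy-2-[3-methoxy-4-(methoxymethoxy)phenyl]-2,3-dihydro-1-benzofuran-3-yl]methanol | COc1cc([C@@H]2Oc3c(OC)cc(/C=C/c4cc(OCOC)cc(OCOC)c4)cc3[C@H]2CO)ccc1OCOC | intermediate
19 | Gnetofuran A | COc1cc([C@@H]2Oc3c(OC)cc(/C=C/c4cc(O)cc(O)c4)cc3[C@H]2CO)ccc1O | target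

**Step count and risks**

Total step count: 13. Longest linear sequence: 10 steps (1, 2, 3, 4, 6, 7, 8, 9, 12, 13).

Step 6 (proposed new method). After the conjugate addition, simple loss of methanol and aromatisation may outrun the ketal exchange, so that the C2 oxygen never reaches C7a. The crowded carbon–carbon bond formation may also be slow enough for the ketene acetal to decompose by β-elimination of silanol. The fallback uses known chemistry, keeps the same two ring bonds formed in one flask, and sets out from β-keto ester 3 and monoketal 7. Base-catalysed Michael addition (NaOMe cat., MeOH) followed by acid (TsOH, toluene) should give methyl 5-hydroxy-7-methoxy-2-[3-methoxy-4-(methoxymethoxy)phenyl]-1-benzofuran-3-carboxylate F1, the established outcome for 1,3-dicarbonyl compounds and quinone monoketals. Conjugate reduction with magnesium in methanol (NH4Cl buffer) should give the racemic 2,3-trans ester, rac-methyl (2R,3R)-5-hydroxy-7-methoxy-2-[3-methoxy-4-(methoxymethoxy)phenyl]-2,3-dihydro-1-benzofuran-3-carboxylate F2. Preparative chromatography on a chiral stationary phase then delivers the (2R,3R)-enantiomer, and the route is rejoined at compound 12.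

Step 7. The ester enolate may expel the aryl oxide by β-elimination and reclose, which would erode the enantiopurity set in step 3, or equilibration may stop short of the trans isomer. The fallback moves the equilibration to the aldehyde oxidation level, where a weak amine suffices, and sets out from compound 11. Partial reduction (DIBAL-H, toluene, −78 °C) should give (2R)-5-hydroxy-7-methoxy-2-[3-methoxy-4-(methoxymethoxy)phenyl]-2,3-dihydro-1-benzofuran-3-carbaldehyde F3 as its C3 epimers. Et3N in CH2Cl2 should equilibrate this to the trans aldehyde, (2R,3R)-5-hydroxy-7-methoxy-2-[3-methoxy-4-(methoxymethoxy)phenyl]-2,3-dihydro-1-benzofuran-3-carbaldehyde F4. NaBH4 in MeOH then gives (2R,3S)-3-(hydroxymethyl)-7-methoxy-2-[3-methoxy-4-(methoxymethoxy)phenyl]-2,3-dihydro-1-benzofuran-5-ol F5, and phenol-selective triflation (PhNTf2, K2CO3, THF) rejoins the route at compound 14.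

Step 12. Insertion may occur with the opposite regiochemistry to give a 1,1-diarylethene, or the triflate may be cleaved at sulfur under hot amine and DMF and return the phenol. The fallback fixes the alkene geometry and position in the coupling partner and sets out from aldehyde 16. Boron-Wittig olefination with bis(pinacolatoboryl)methane and LiTMP (THF, −78 °C to rt) should give 2-[(E)-2-[3,5-bis(methoxymethoxy)phenyl]ethenyl]-4,4,5,5-tetramethyl-1,3,2-dioxaborolane F6. Suzuki–Miyaura coupling of F6 with triflate 14 (Pd(PPh3)4, K3PO4, dioxane/water, 80 °C) rejoins the route at compound 18.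

**Further compounds**

F1 | step 6 | methyl 5-hydroxy-7-methoxy-2-[3-methoxy-4-(methoxymethoxy)phenyl]-1-benzofuran-3-carboxylate | COC(=O)c1c(-c2ccc(OCOC)c(OC)c2)oc2c(OC)cc(O)cc12
F2 | step 6 | rac-methyl (2R,3R)-5-hydroxy-7-methoxy-2-[3-methoxy-4-(methoxymethoxy)phenyl]-2,3-dihydro-1-benzofuran-3-carboxylate (both trans enantiomers) | COc1cc([C@@H]2Oc3c(OC)cc(O)cc3[C@H]2C(=O)OC)ccc1OCOC.COc1cc([C@H]2Oc3c(OC)cc(O)cc3[C@@H]2C(=O)OC)ccc1OCOC
F3 | step 7 | (2R)-5-hydroxy-7-methoxy-2-[3-methoxy-4-(methoxymethoxy)phenyl]-2,3-dihydro-1-benzofuran-3-carbaldehyde, C3 epimers | COc1cc([C@@H]2Oc3c(OC)cc(O)cc3C2C=O)ccc1OCOC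
F4 | step 7 | (2R,3R)-5-hydroxy-7-methoxy-2-[3-methoxy-4-(methoxymethoxy)phenyl]-2,3-dihydro-1-benzofuran-3-carbaldehyde | COc1cc([C@@H]2Oc3c(OC)cc(O)cc3[C@H]2C=O)ccc1OCOC
F5 | step 7 | (2R,3S)-3-(hydroxymethyl)-7-methoxy-2-[3-methoxy-4-(methoxymethoxy)phenyl]-2,3-dihydro-1-benzofuran-5-ol | COc1cc([C@@H]2Oc3c(OC)cc(O)cc3[C@H]2CO)ccc1OCOC
F6 | step 12 | 2-[(E)-2-[3,5-bis(methoxymethoxy)phenyl]ethenyl]-4,4,5,5-tetramethyl-1,3,2-dioxaborolane | COCOc1cc(/C=C/B2OC(C)(C)C(C)(C)O2)cc(OCOC)c1
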